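The bicyclo[3.1.1]heptenone core (cyclobutane C4–C5–C11–C10 fused to enone ring C1–C2=C3–C4–C5–C11) is treated as the ring-contracted isomer of a norbornene. An intramolecular Diels–Alder reaction of a 5,5-disubstituted 1-silyloxycyclopentadiene with a tethered (E)-nitroalkene builds that norbornene and the seven-membered ring at once. A Tiffeneau–Demjanov shift of bridge carbon C10 from the oxygenated bridgehead C1 to C11 then forms the C10–C11 cyclobutane bond and unveils the C1 ketone conjugated with C2=C3. The feature exploited is the 1,2-relation of the C1 carbonyl and quaternary C10 across C11. The precursor is an endo-2-amino-norbornen-1-ol.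

Key step: step 12

Remark: atom labels C1–C11 follow longipinane numbering of the target and are kept for every intermediate. C1 is the ketone carbon, C2=C3(Me) the enone, C4 and C5 the cyclobutane CH groups, C6 the CMe2 carbon, C7 the CH–O(methacrylate), C8 the CH2, C9 the CH–O(isobutyrate), C10 the quaternary C–Me and C11 the CH between C1 and C10. In step 1 the ligand enantiomer is the one that delivers the 3R alcohol.

Step 1
Reactants: 1 3,3-diethoxypropan-1-ol; 2 3-methylbuta-1,2-diene
Product: 3 (3R)-1,1-diethoxy-4,4-dimethylhex-5-en-3-ol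
Conditions: [Ir(cod)Cl]2 (2.5 mol%), SEGPHOS (5 mol%), 4-cyano-3-nitrobenzoic acid (10 mol%), allyl acetate (10 mol%), Cs2CO3 (20 mol%), toluene, 60 °C
Reagents that add atoms: none
Why: Iridium-catalysed transfer-hydrogenative carbonyl reverse prenylation from the alcohol oxidation level: the alcohol is dehydrogenated to the aldehyde, the allene is hydrometalated to a 1,1-dimethylallyl iridium species that adds at its substituted terminus through a closed chair transition state, and the chiral bisphosphine sets C7 as R while the gem-dimethyl carbon C6 and the C5 vinyl group arrive in the same operation.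

Step 2
Reactants: 3 (3R)-1,1-diethoxy-4,4-dimethylhex-5-en-3-ol
Product: 4 1-({[(3R)-1,1-diethoxy-4,4-dimethylhex-5-en-3-yl]oxy}methyl)-4-methoxybenzene
Conditions: NaH, 4-methoxybenzyl chloride, Bu4NI (cat.), DMF, 0 °C to rt
Reagents that add atoms: 4-methoxybenzyl chloride, COc1ccc(CCl)cc1
Why: Williamson etherification of the hindered secondary alkoxide; the p-methoxybenzyl ether is the β-alkoxy group needed for 1,3-induction in step 5 and can be removed at the end without touching esters or the enone.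

Step 3
Reactants: 4 1-({[(3R)-1,1-diethoxy-4,4-dimethylhex-5-en-3-yl]oxy}methyl)-4-methoxybenzene
Product: 5 (3R)-3-[(4-methoxyphenyl)methoxy]-4,4-dimethylhex-5-enal
Conditions: pyridinium p-toluenesulfonate (20 mol%), acetone/H2O (4:1), 45 °C
Reagents that add atoms: water, O
Why: Mild acid-catalysed acetal hydrolysis unveils the C9 aldehyde; the p-methoxybenzyl ether and the alkene tolerate the weak acid and the C7 stereocentre is not enolizable.

Step 4
Reactants: 6 3-methylcyclopent-2-en-1-one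
Product: 8 1-methyl-3-(trimethylsilyloxy)cyclopenta-1,3-diene, via lithium cross-conjugated dienolate 7 (not isolated)
Conditions: LiN(iPr)2, THF, −78 °C; then Me3SiCl, −78 to 0 °C; pentane, filtration, used at once
Reagents that add atoms: chlorotrimethylsilane, C[Si](C)(C)Cl
Why: Kinetic α′-deprotonation of the enone and O-silylation (silyl enol ether formation) give the cross-conjugated silyl dienol ether, which is nucleophilic at the future C10.

Step 5
Reactants: 5 (3R)-3-[(4-methoxyphenyl)methoxy]-4,4-dimethylhex-5-enal; 8 1-methyl-3-(trimethylsilyloxy)cyclopenta-1,3-diene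
Product: 9 5-[(1R,3R)-1-hydroxy-3-[(4-methoxyphenyl)methoxy]-4,4-dimethylhex-5-en-1-yl]-3-methylcyclopent-2-en-1-one (both C10 epimers)
Conditions: BF3·OEt2 (1.1 equiv), CH2Cl2, −78 °C; then aq. NaHCO3
Reagents that add atoms: none
Why: Mukaiyama aldol addition through an open transition state; with the monodentate Lewis acid the β-alkoxy stereocentre C7 directs attack 1,3-anti (polar non-chelate model), which should set C9 as R, while the C10 mixture is erased in step 6.

Step 6
Reactants: 9 5-[(1R,3R)-1-hydroxy-3-[(4-methoxyphenyl)methoxy]-4,4-dimethylhex-5-en-1-yl]-3-methylcyclopent-2-en-1-one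
Product: 11 (5S)-5-[(1R,3R)-1-hydroxy-3-[(4-methoxyphenyl)methoxy]-4,4-dimethylhex-5-en-1-yl]-3,5-dimethylcyclopent-2-en-1-one, via dilithium aldolate enolate 10 (not isolated)
Conditions: LiN(iPr)2 (2.3 equiv), THF, −78 to −45 °C; then MeI, DMPU, −78 to −30 °C; AcOH quench at −78 °C
Reagents that add atoms: iodomethane, CI
Why: Fráter–Seebach-type alkylation: kinetic α′-deprotonation of the lithium aldolate gives a six-membered lithium chelate (O9–Li–O1) in which the C8 chain blocks one enolate face, so iodomethane enters anti to it and the methyl group ends anti, the ring CH2 (C4) syn, to the C9 oxygen, which sets the quaternary centre C10 from either C10 epimer of 9.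

Step 7
Reactants: 11 (5S)-5-[(1R,3R)-1-hydroxy-3-[(4-methoxyphenyl)methoxy]-4,4-dimethylhex-5-en-1-yl]-3,5-dimethylcyclopent-2-en-1-one
Product: 12 (1R,3R)-1-[(1S)-1,4-dimethyl-2-oxocyclopent-3-en-1-yl]-3-[(4-methoxyphenyl)methoxy]-4,4-dimethylhex-5-en-1-yl 2-methylpropanoate
Conditions: 2-methylpropanoyl chloride, pyridine, DMAP (cat.), CH2Cl2, 0 to 40 °C
Reagents that add atoms: 2-methylpropanoyl chloride, CC(C)C(Cl)=O
Why: DMAP-catalysed acylation installs the final C9 isobutyrate and blocks retro-aldol cleavage of the congested β-hydroxy ketone; no elimination is possible because C10 is quaternary.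

Step 8
Reactants: 12 (1R,3R)-1-[(1S)-1,4-dimethyl-2-oxocyclopent-3-en-1-yl]-3-[(4-methoxyphenyl)methoxy]-4,4-dimethylhex-5-en-1-yl 2-methylpropanoate
Product: 14 (1R,3R)-1-[(1S)-1,4-dimethyl-2-oxocyclopent-3-en-1-yl]-3-[(4-methoxyphenyl)methoxy]-4,4-dimethyl-5-oxopentyl 2-methylpropanoate, via vicinal diol 13 (not isolated)
Conditions: OsO4 (2 mol%), NaIO4 (4 equiv), 2,6-lutidine, 1,4-dioxane/H2O (3:1), rt
Reagents that add atoms: sodium periodate, [Na+].[O-]I(=O)(=O)=O
Why: Lemieux–Johnson oxidation: OsO4 dihydroxylates the monosubstituted C5 vinyl group faster than the electron-poor trisubstituted enone alkene and periodate cleaves the diol to the non-enolizable C5 aldehyde.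

Step 9
Reactants: 14 (1R,3R)-1-[(1S)-1,4-dimethyl-2-oxocyclopent-3-en-1-yl]-3-[(4-methoxyphenyl)methoxy]-4,4-dimethyl-5-oxopentyl 2-methylpropanoate
Product: 17 (1R,3R,5E)-1-[(1S)-1,4-dimethyl-2-oxocyclopent-3-en-1-yl]-3-[(4-methoxyphenyl)methoxy]-4,4-dimethyl-6-nitrohex-5-en-1-yl 2-methylpropanoate, via nitro alcohol 15 (not isolated), via nitro alcohol mesylate 16 (not isolated)
Conditions: MeNO2 (10 equiv), N,N,N′,N′-tetramethylguanidine (10 mol%), THF, 0 °C; volatiles removed; then MsCl, iPr2NEt, CH2Cl2, −20 to 0 °C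
Reagents that add atoms: nitromethane, C[N+](=O)[O-]
Why: Henry reaction of the non-enolizable aldehyde followed by mesylation and E1cB elimination gives the thermodynamically preferred (E)-nitroalkene, whose geometry later fixes the endo position of nitrogen.

Step 10
Reactants: 17 (1R,3R,5E)-1-[(1S)-1,4-dimethyl-2-oxocyclopent-3-en-1-yl]-3-[(4-methoxyphenyl)methoxy]-4,4-dimethyl-6-nitrohex-5-en-1-yl 2-methylpropanoate
Product: 20 endo-nitro norbornenol cycloadduct, via trimethylsilyl dienol ether 18 (not isolated), via silylated cycloadduct 19 (not isolated)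
Conditions: Me3SiOTf (1.5 equiv), iPr2NEt (3 equiv), CH2Cl2, −78 to 0 °C; then toluene (0.005 M), 60 °C; then citric acid, MeOH, 0 °C
Reagents that add atoms: none
Why: Soft enolization at the γ-carbon C4 gives the 1-silyloxycyclopentadiene (C10 is quaternary, so no [1,5]-hydrogen shift scrambles it, and the transoid exocyclic isomer cannot cycloadd and equilibrates), which undergoes an intramolecular normal-demand Diels–Alder reaction in which the tether on C10 forces the dienophile onto the face syn to C9 (sets C1, C4 and C5), the nucleophilic diene terminus C4 pairs with the electrophilic β-carbon C5 (C11 to C1), and the E alkene together with the necessarily exo C5–C6 bond places the nitro group endo at C11; the acidic work-up cleaves the bridgehead silyl ether.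

Step 11
Reactants: 20 endo-nitro norbornenol cycloadduct
Product: 21 endo-amino norbornenol
Conditions: Zn dust (30 equiv), AcOH/THF (1:1), 0 °C to rt
Reagents that add atoms: none
Why: Zinc in acetic acid reduces the secondary nitro group to the primary amine under non-basic conditions, so neither retro-Henry cleavage nor epimerization at C11 (both base-mediated) should occur, and the alkene, the ester and the p-methoxybenzyl ether are inert.

Step 12
Reactants: 21 endo-amino norbornenol
Product: 23 (4R,5S,7R,9R,10R,11R)-7-[(4-methoxyphenyl)methoxy]-1-oxolongipin-2-en-9-yl 2-methylpropanoate, via endo diazonium acetate 22 (not isolated)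
Conditions: NaNO2 (3 equiv), AcOH/H2O (4:1), 0 °C to rt
Reagents that add atoms: none
Why: Nitrosation gives the endo C11 diazonium ion 22; as N2 departs, the C1–C10 σ-bond, which lies antiperiplanar (about 155°) to C11–N, shifts to C11 while the C1 hydroxyl oxygen becomes the carbonyl (deaminative semipinacol rearrangement of Tiffeneau–Demjanov type). The closest known reaction type is the nitrous-acid ring contraction of trans-2-aminocycloalkanols to acylcycloalkanes and the pinacol-type bicyclo[2.2.2]octenol to bicyclo[3.2.1]octenone shift; here it runs in the bornane-to-pinane direction, paid for by C=O formation and loss of N2. The new C10–C11 bond closes the cyclobutane C4–C5–C11–C10 by a suprafacial 1,2-alkyl shift: the cyclopentane C1–C11–C5–C4–C10 contracts by one atom while the cyclopentene C1–C2=C3–C4–C10 expands to the cyclohexenone, so no chain-cyclization mode applies. C11 is formed with inversion (C10 arrives on the exo face, anti to the endo leaving group) and C10 migrates with retention, which gives 11R and 10R, while C4, C5, C7 and C9 are untouched. The step must select migration of C10 over migration of vinyl C2, hydride shift from C5 and capture of a free cation by the C2=C3 π bond; only C1–C10 is antiperiplanar to the endo C–N bond (C1–C2 is gauche, H5 and the π bond lie on the leaving-group face), a geometry fixed by the (E)-nitroalkene and the exo tether in step 10. The oxygen lone pair at C1 should make the shift concerted with N2 loss, and the enone C1(=O)–C2=C3 emerges directly.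

Step 13
Reactants: 23 (4R,5S,7R,9R,10R,11R)-7-[(4-methoxyphenyl)methoxy]-1-oxolongipin-2-en-9-yl 2-methylpropanoate
Product: 24 (4R,5S,7R,9R,10R,11R)-7-hydroxy-1-oxolongipin-2-en-9-yl 2-methylpropanoate
Conditions: DDQ (1.5 equiv), CH2Cl2/pH 7 phosphate buffer (10:1), 0 °C to rt
Reagents that add atoms: none
Why: Oxidative cleavage of the p-methoxybenzyl ether by DDQ (oxidation to the oxocarbenium ion and hydrolysis) frees the C7 hydroxyl without affecting the enone, the cyclobutane or the isobutyrate.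

Step 14
Reactants: 24 (4R,5S,7R,9R,10R,11R)-7-hydroxy-1-oxolongipin-2-en-9-yl 2-methylpropanoate
Product: 25 (4R,5S,7R,9R,10R,11R)-9-(2-methylpropanoyloxy)-1-oxolongipin-2-en-7-yl 2-methylprop-2-enoate (CNP0214356.1)
Conditions: 2-methylprop-2-enoyl chloride, Et3N, DMAP (cat.), BHT (trace), CH2Cl2, 0 °C to rt
Reagents that add atoms: 2-methylprop-2-enoyl chloride, C=C(C)C(Cl)=O
Why: DMAP-catalysed acylation of the neopentyl-type C7 alcohol with the acid chloride gives the methacrylate; low temperature and a radical inhibitor suppress acyl migration from O9 and polymerization.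

Compound list

1 | 3,3-diethoxypropan-1-ol | CCOC(OCC)CCO | starting material
2 | 3-methylbuta-1,2-diene | CC(C)=C=C | starting material
3 | (3R)-1,1-diethoxy-4,4-dimethylhex-5-en-3-ol | CCOC(OCC)C[C@@H](O)C(C)(C)C=C | intermediate
4 | 1-({[(3R)-1,1-diethoxy-4,4-dimethylhex-5-en-3-yl]oxy}methyl)-4-methoxybenzene | CCOC(OCC)C[C@@H](OCc1ccc(OC)cc1)C(C)(C)C=C | intermediate
5 | (3R)-3-[(4-methoxyphenyl)methoxy]-4,4-dimethylhex-5-enal | O=CC[C@@H](OCc1ccc(OC)cc1)C(C)(C)C=C | intermediate
6 | 3-methylcyclopent-2-en-1-one | CC1=CC(=O)CC1 | starting material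
7 | lithium 4-methylcyclopenta-1,3-dien-2-olate (cross-conjugated dienolate, not isolated) | [Li+].CC1=CC([O-])=CC1 | intermediate
8 | 1-methyl-3-(trimethylsilyloxy)cyclopenta-1,3-diene | CC1=CC(O[Si](C)(C)C)=CC1 | intermediate
9 | 5-[(1R,3R)-1-hydroxy-3-[(4-methoxyphenyl)methoxy]-4,4-dimethylhex-5-en-1-yl]-3-methylcyclopent-2-en-1-one (C10 epimers) | CC1=CC(=O)C(C1)[C@H](O)C[C@@H](OCc2ccc(OC)cc2)C(C)(C)C=C | intermediate
10 | dilithium aldolate enolate of 9 (not isolated) | [Li+].[Li+].CC1=CC([O-])=C(C1)[C@H]([O-])C[C@@H](OCc2ccc(OC)cc2)C(C)(C)C=C | intermediate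
11 | (5S)-5-[(1R,3R)-1-hydroxy-3-[(4-methoxyphenyl)methoxy]-4,4-dimethylhex-5-en-1-yl]-3,5-dimethylcyclopent-2-en-1-one | CC1=CC(=O)[C@@](C)(C1)[C@H](O)C[C@@H](OCc2ccc(OC)cc2)C(C)(C)C=C | intermediate
12 | (1R,3R)-1-[(1S)-1,4-dimethyl-2-oxocyclopent-3-en-1-yl]-3-[(4-methoxyphenyl)methoxy]-4,4-dimethylhex-5-en-1-yl 2-methylpropanoate | CC1=CC(=O)[C@@](C)(C1)[C@H](OC(=O)C(C)C)C[C@@H](OCc2ccc(OC)cc2)C(C)(C)C=C | intermediate
13 | vicinal diol from dihydroxylation of the vinyl group of 12 (not isolated, diol carbinol epimers) | CC1=CC(=O)[C@@](C)(C1)[C@H](OC(=O)C(C)C)C[C@@H](OCc2ccc(OC)cc2)C(C)(C)C(O)CO | intermediate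
14 | (1R,3R)-1-[(1S)-1,4-dimethyl-2-oxocyclopent-3-en-1-yl]-3-[(4-methoxyphenyl)methoxy]-4,4-dimethyl-5-oxopentyl 2-methylpropanoate | CC1=CC(=O)[C@@](C)(C1)[C@H](OC(=O)C(C)C)C[C@@H](OCc2ccc(OC)cc2)C(C)(C)C=O | intermediate
15 | nitro alcohol from Henry addition to 14 (not isolated, C5 carbinol epimers) | CC1=CC(=O)[C@@](C)(C1)[C@H](OC(=O)C(C)C)C[C@@H](OCc2ccc(OC)cc2)C(C)(C)C(O)C[N+](=O)[O-] | intermediate
16 | methanesulfonate of 15 (not isolated) | CC1=CC(=O)[C@@](C)(C1)[C@H](OC(=O)C(C)C)C[C@@H](OCc2ccc(OC)cc2)C(C)(C)C(OS(C)(=O)=O)C[N+](=O)[O-] | intermediate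
17 | (1R,3R,5E)-1-[(1S)-1,4-dimethyl-2-oxocyclopent-3-en-1-yl]-3-[(4-methoxyphenyl)methoxy]-4,4-dimethyl-6-nitrohex-5-en-1-yl 2-methylpropanoate | CC1=CC(=O)[C@@](C)(C1)[C@H](OC(=O)C(C)C)C[C@@H](OCc2ccc(OC)cc2)C(C)(C)/C=C/[N+](=O)[O-] | intermediate
18 | (1R,3R,5E)-1-[(1S)-1,4-dimethyl-2-(trimethylsilyloxy)cyclopenta-2,4-dien-1-yl]-3-[(4-methoxyphenyl)methoxy]-4,4-dimethyl-6-nitrohex-5-en-1-yl 2-methylpropanoate (not isolated) | CC1=C[C@@](C)([C@H](OC(=O)C(C)C)C[C@@H](OCc2ccc(OC)cc2)C(C)(C)/C=C/[N+](=O)[O-])C(O[Si](C)(C)C)=C1 | intermediate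
19 | silylated cycloadduct (not isolated): bicyclo[2.2.1]hept-2-ene C1–C2=C3–C4–C5–C11 with one-carbon bridge C10, bridged from C10 to C5 by C9–C8–C7–C6; C1 OSiMe3, C3 Me, C10 Me syn to C2=C3, C11 NO2 endo, C5 H endo, C6 Me2, C7 O-(4-methoxybenzyl), C9 O-(2-methylpropanoyl) | COc1ccc(CO[C@@H]2C[C@@H](OC(=O)C(C)C)[C@@]3(C)[C@]4(O[Si](C)(C)C)C=C(C)[C@H]3[C@@H]([C@H]4[N+](=O)[O-])C2(C)C)cc1 | intermediate
20 | endo-nitro norbornenol cycloadduct: as 19 with free C1 OH | COc1ccc(CO[C@@H]2C[C@@H](OC(=O)C(C)C)[C@@]3(C)[C@]4(O)C=C(C)[C@H]3[C@@H]([C@H]4[N+](=O)[O-])C2(C)C)cc1 | intermediate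
21 | endo-amino norbornenol: as 20 with C11 NH2 endo | COc1ccc(CO[C@@H]2C[C@@H](OC(=O)C(C)C)[C@@]3(C)[C@]4(O)C=C(C)[C@H]3[C@@H]([C@H]4N)C2(C)C)cc1 | intermediate
22 | endo C11 diazonium acetate of 21 (not isolated) | COc1ccc(CO[C@@H]2C[C@@H](OC(=O)C(C)C)[C@@]3(C)[C@]4(O)C=C(C)[C@H]3[C@@H]([C@H]4[N+]#N)C2(C)C)cc1.CC(=O)[O-] | intermediate
23 | (4R,5S,7R,9R,10R,11R)-7-[(4-methoxyphenyl)methoxy]-1-oxolongipin-2-en-9-yl 2-methylpropanoate | COc1ccc(CO[C@@H]2C[C@@H](OC(=O)C(C)C)[C@@]3(C)[C@@H]4C(=O)C=C(C)[C@H]3[C@@H]4C2(C)C)cc1 | intermediate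
24 | (4R,5S,7R,9R,10R,11R)-7-hydroxy-1-oxolongipin-2-en-9-yl 2-methylpropanoate | O[C@@H]1C[C@@H](OC(=O)C(C)C)[C@@]2(C)[C@@H]3C(=O)C=C(C)[C@H]2[C@@H]3C1(C)C | intermediate
25 | (4R,5S,7R,9R,10R,11R)-9-(2-methylpropanoyloxy)-1-oxolongipin-2-en-7-yl 2-methylprop-2-enoate (CNP0214356.1) | C=C(C)C(=O)O[C@@H]1C[C@@H](OC(=O)C(C)C)[C@@]2(C)[C@@H]3C(=O)C=C(C)[C@H]2[C@@H]3C1(C)C | target

Total step count: 14. Longest linear sequence: 13 steps (steps 1–3 and 5–14; step 4 is the side branch).

Steps most likely to fail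

Step 12 (key step). The diazonium ion may leak into cation-type pathways before the bridge shift takes place: capture by the C2=C3 π bond to give nortricyclyl-type products, or substitution by acetate or water. The fallback replaces the diazonium trigger by a base-triggered sulfonate semipinacol that never passes through a free cation; it sets out from aldehyde 14 and comes back at ketone 23. Boron olefination of 14 (Cl2CHB(pin), CrCl2, LiI, THF, rt) should give the (E)-alkenylboronate F1. Silylation (t-BuMe2SiOTf, iPr2NEt, CH2Cl2) would give the silyl dienol ether F2, which on heating (xylene, 140 °C) should close by the same intramolecular Diels–Alder mode to the endo-boronate cycloadduct F3. Oxidation with retention (NaBO3·4H2O, THF/H2O) would give the endo C11 alcohol F4, and MsCl/Et3N the endo mesylate F5. Fluoride (Bu4NF, THF, 0 °C) then frees the bridgehead alkoxide, which pushes the antiperiplanar C10 shift as the mesylate leaves and delivers 23.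

Step 10. The amine base may oligomerize the nitroalkene while the dienol ether is being formed, and the slow closure of the seven-membered tether ring leaves time for intermolecular cycloaddition. The fallback masks the dienophile until the diene is in place; it sets out from nitro alcohol 15 (isolated in this variant) and comes back at dienol ether 18. Acetylation (Ac2O, DMAP, CH2Cl2) would give the β-acetoxy nitro compound F6. Silylation at −78 °C (Me3SiOTf, iPr2NEt) would give its trimethylsilyl dienol ether F7; on warming in dilute toluene the amine eliminates acetic acid, so that 18 is released slowly and only with the diene already present, and it cyclizes to 19 and then 20 as in the main route.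

Step 6. The lithium aldolate may undergo γ-deprotonation or retro-aldol cleavage, and facial control of the methylation may erode. The fallback sets the quaternary centre by the classical ester version of the same alkylation and builds the cyclopentenone afterwards; it sets out from aldehyde 5 and comes back at 11. Commercial ethyl 4-methylpent-4-enoate would be converted (LiN(iPr)2, Me3SiCl) into the silyl ketene acetal F8, whose BF3·OEt2-mediated Mukaiyama aldol with 5 should give the 1,3-anti β-hydroxy ester F9. Fráter–Seebach methylation (LiN(iPr)2, 2.2 equiv; MeI) would give the quaternary ester F10. LiAlH4 would give the diol F11, and TEMPO/PhI(OAc)2 the hydroxy aldehyde F12. Vinylmagnesium bromide would give the allylic alcohol F13, and MnO2 the vinyl ketone F14. Ring-closing metathesis (Hoveyda–Grubbs second-generation catalyst, toluene, 80 °C) between the vinyl ketone and the 2-methylallyl group would then close the 3-methylcyclopentenone and give 11.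

Further compounds

F1 | step 12 | (1R,3R,5E)-1-[(1S)-1,4-dimethyl-2-oxocyclopent-3-en-1-yl]-3-[(4-methoxyphenyl)methoxy]-4,4-dimethyl-6-(4,4,5,5-tetramethyl-1,3,2-dioxaborolan-2-yl)hex-5-en-1-yl 2-methylpropanoate | CC1=CC(=O)[C@@](C)(C1)[C@H](OC(=O)C(C)C)C[C@@H](OCc2ccc(OC)cc2)C(C)(C)/C=C/B3OC(C)(C)C(C)(C)O3
F2 | step 12 | tert-butyldimethylsilyl dienol ether of F1 | CC1=C[C@@](C)([C@H](OC(=O)C(C)C)C[C@@H](OCc2ccc(OC)cc2)C(C)(C)/C=C/B3OC(C)(C)C(C)(C)O3)C(O[Si](C)(C)C(C)(C)C)=C1
F3 | step 12 | endo-boronate cycloadduct (as 19 with C1 OSi(t-Bu)Me2 and C11 B(pin) endo) | COc1ccc(CO[C@@H]2C[C@@H](OC(=O)C(C)C)[C@@]3(C)[C@]4(O[Si](C)(C)C(C)(C)C)C=C(C)[C@H]3[C@@H]([C@H]4B5OC(C)(C)C(C)(C)O5)C2(C)C)cc1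
F4 | step 12 | endo C11 alcohol (as F3 with C11 OH endo) | COc1ccc(CO[C@@H]2C[C@@H](OC(=O)C(C)C)[C@@]3(C)[C@]4(O[Si](C)(C)C(C)(C)C)C=C(C)[C@H]3[C@@H]([C@H]4O)C2(C)C)cc1
F5 | step 12 | endo C11 methanesulfonate of F4 | COc1ccc(CO[C@@H]2C[C@@H](OC(=O)C(C)C)[C@@]3(C)[C@]4(O[Si](C)(C)C(C)(C)C)C=C(C)[C@H]3[C@@H]([C@H]4OS(C)(=O)=O)C2(C)C)cc1
F6 | step 10 | acetate of nitro alcohol 15 | CC1=CC(=O)[C@@](C)(C1)[C@H](OC(=O)C(C)C)C[C@@H](OCc2ccc(OC)cc2)C(C)(C)C(OC(C)=O)C[N+](=O)[O-]
F7 | step 10 | trimethylsilyl dienol ether of F6 | CC1=C[C@@](C)([C@H](OC(=O)C(C)C)C[C@@H](OCc2ccc(OC)cc2)C(C)(C)C(OC(C)=O)C[N+](=O)[O-])C(O[Si](C)(C)C)=C1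
F8 | step 6 | [(1-ethoxy-4-methylpenta-1,4-dien-1-yl)oxy]trimethylsilane | CCOC(O[Si](C)(C)C)=CCC(C)=C
F9 | step 6 | ethyl (3R,5R)-3-hydroxy-5-[(4-methoxyphenyl)methoxy]-6,6-dimethyl-2-(2-methylprop-2-en-1-yl)oct-7-enoate (C2 epimers) | CCOC(=O)C(CC(C)=C)[C@H](O)C[C@@H](OCc1ccc(OC)cc1)C(C)(C)C=C
F10 | step 6 | ethyl (2S,3R,5R)-3-hydroxy-5-[(4-methoxyphenyl)methoxy]-2,6,6-trimethyl-2-(2-methylprop-2-en-1-yl)oct-7-enoate | CCOC(=O)[C@@](C)(CC(C)=C)[C@H](O)C[C@@H](OCc1ccc(OC)cc1)C(C)(C)C=C
F11 | step 6 | (2R,3R,5R)-5-[(4-methoxyphenyl)methoxy]-2,6,6-trimethyl-2-(2-methylprop-2-en-1-yl)oct-7-ene-1,3-diol | OC[C@@](C)(CC(C)=C)[C@H](O)C[C@@H](OCc1ccc(OC)cc1)C(C)(C)C=C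
F12 | step 6 | (2S,3R,5R)-3-hydroxy-5-[(4-methoxyphenyl)methoxy]-2,6,6-trimethyl-2-(2-methylprop-2-en-1-yl)oct-7-enal | O=C[C@@](C)(CC(C)=C)[C@H](O)C[C@@H](OCc1ccc(OC)cc1)C(C)(C)C=C
F13 | step 6 | (5R,7R)-7-[(4-methoxyphenyl)methoxy]-4,8,8-trimethyl-4-(2-methylprop-2-en-1-yl)deca-1,9-diene-3,5-diol (C4 as in 11, C3 epimers) | C=CC(O)[C@@](C)(CC(C)=C)[C@H](O)C[C@@H](OCc1ccc(OC)cc1)C(C)(C)C=C
F14 | step 6 | (5R,7R)-5-hydroxy-7-[(4-methoxyphenyl)methoxy]-4,8,8-trimethyl-4-(2-methylprop-2-en-1-yl)deca-1,9-dien-3-one (C4 as in 11) | C=CC(=O)[C@@](C)(CC(C)=C)[C@H](O)C[C@@H](OCc1ccc(OC)cc1)C(C)(C)C=C
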